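Numbering (elemane): ring A = C10 (CH3, vinyl C1=C2), C9 (CH2), C8 (OAc), C7, C6 (O), C5 (isopropenyl, C4). Lactone ring B = C6–O–C12(=O)–C11(CH3, O-angeloyl)–C7.
Enabling feature: C1 on C10 and C11 on C7 stand 1,4-cis on ring A and anti to the C8 acetate. A temporary C1–C11 bond therefore turns ring A into a bicyclo[2.2.2]octene whose third ring, C1–C10–C5–C6–C7–C11, is an oxidised 2-methoxyphenol.
Retrosynthesis: cut the angelate ester, C11–O, ring B (C12–O and the C12 oxidation level), the methylene carbons C2 and C13, one methyl each on C4 and C11, and C6–O. Re-join C1–C11, then cut C9–C10 and C7–C8 together (retro-[4+2]) to vinyl acetate, methanol and an acetyl-activated guaiacol.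
Forward: arene, then ring A plus the temporary ring in one three-component dearomatisation/Diels–Alder step. C5/C6 are set on the cage, glycol cleavage opens C1–C11, two methylenations follow, and ring B is made last.
Stereochemistry: C7, C8 and C10 come from the ortho/endo-selective cycloaddition, with the absolute sense fixed by lipase resolution of the adduct. C6 and C5 come from the cage faces and C11 from convex-face oxidation of the cis-lactone enolate. The acetate delivered by vinyl acetate is kept to the end.

Key step: step 3

Remark: the SMILES is read as (5R,6S,7R,8S,10R,11S) in elemane numbering. This is a cis-fused 6,12-lactone (H6 and H7 syn), with the C8 acetate anti to C11 and the angelate on the H7 face of ring B. "Cage" means the bicyclo[2.2.2]octane built from C10, C9, C8, C7, C6, C5, C1 and C11.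

Step 1
Reactants: 1 2,3-dimethoxytoluene; 2 acetyl chloride
Product: 3 1-(3,4-dimethoxy-2-methylphenyl)ethanone
Conditions: AlCl3 (1.2 equiv), CH2Cl2, 0 °C
Reagents that add atoms: acetyl chloride CC(=O)Cl
Why: Friedel–Crafts acylation, which should go para to the conjugated 3-methoxy group (and ortho to the methyl group) because the 2-methoxy group, flanked on both sides, is twisted out of conjugation; no stereocentre is formed.

Step 2
Reactants: 3 1-(3,4-dimethoxy-2-methylphenyl)ethanone
Product: 4 1-(4-hydroxy-3-methoxy-2-methylphenyl)ethanone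
Conditions: NaSEt (2.5 equiv), DMF, 110 °C; then 1 M HCl
Reagents that add atoms: none
Why: Nucleophilic aryl methyl ether cleavage by thiolate (SN2 at the methyl carbon), selective for the methoxy group para to the acetyl group because only that one releases a carbonyl-stabilised phenoxide.

Step 3
Reactants: 4 1-(4-hydroxy-3-methoxy-2-methylphenyl)ethanone; 5 methanol; 6 vinyl acetate
Product: 8 rac-7-endo-acetoxy-5-acetyl-3,3-dimethoxy-4-methylbicyclo[2.2.2]oct-5-en-2-one, via masked o-benzoquinone 7 (not isolated)
Conditions: PhI(OAc)2 (1.1 equiv), MeOH, 0 °C; MeOH removed under reduced pressure; vinyl acetate (neat, large excess), BHT (trace), sealed tube, 90 °C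
Reagents that add atoms: methanol CO; vinyl acetate C=COC(C)=O
Why: PhI(OAc)2 oxidises phenol 4 at the methoxy-bearing ortho carbon (C1), methanol is captured there to give the 6,6-dimethoxycyclohexa-2,4-dienone 7, and its ring-locked s-cis diene C10=C5–C6=C7 then adds vinyl acetate in a concerted, asynchronous inverse-electron-demand [4+2] cycloaddition, the closest known reaction type being the Diels–Alder reaction of masked o-benzoquinones with vinyl ethers, vinyl sulfides and styrenes. The single suprafacial [π4s+π2s] event closes two six-membered rings at once, the cyclohexene C10–C9–C8–C7–C6–C5 (ring A of the target) and the ring C10–C9–C8–C7–C11–C1, so that the bicyclo[2.2.2]octenone cage arises. Regioselectivity: C10 is both the delta carbon of the C11 dienone and the beta carbon of the C5 acetyl group and so carries the largest LUMO coefficient, hence it binds the nucleophilic CH2 terminus (C9) while the acetoxy-bearing carbon (C8) binds C7 next to the ketone. C10 and C7 are set together by the cyclic diene, which places C1 and C11 on the same face of ring A, and C8 is set by the endo rule (acetoxy under the diene, syn to the new C5=C6 bond, anti to the C1–C11 bridge). The step also needs cross-addition to win over dimerisation of 7, which the fully substituted C5=C10 double bond (the dienophilic site in such dimerisations) secures, and the adduct forms as a racemate that step 4 resolves.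

Step 4
Reactants: 8 rac-7-endo-acetoxy-5-acetyl-3,3-dimethoxy-4-methylbicyclo[2.2.2]oct-5-en-2-one
Product: 9 7-endo-acetoxy-5-acetyl-3,3-dimethoxy-4-methylbicyclo[2.2.2]oct-5-en-2-one as the single (8S) enantiomer (C7 C8 C10 as in the target)
Conditions: Burkholderia cepacia lipase, pH 7 phosphate buffer/MTBE, 30 °C, stopped slightly past half conversion; chromatography
Reagents that add atoms: none
Why: Lipase-catalysed kinetic resolution by enantioselective ester hydrolysis: by the Kazlauskas rule (large group C7, medium group C9) the (8R)-acetate should be hydrolysed faster, so the wanted (8S)-acetate should be recovered unchanged, which fixes the absolute configuration of C7, C8 and C10.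

Step 5
Reactants: 9 cage enone acetate (single enantiomer)
Product: 11 cage beta-hydroxy ketone (C6 OH syn to the C1–C11 bridge; C5 acetyl syn to the C8–C9 bridge; C11 ketone; C1 ketal; C8 OAc), via boronate 10 (not isolated)
Conditions: CuCl (5 mol %), Xantphos (5 mol %), NaOt-Bu (10 mol %), B2pin2 (1.2 equiv), MeOH (2 equiv), THF, rt; then NaBO3·4H2O, THF/H2O, rt
Reagents that add atoms: bis(pinacolato)diboron CC1(C)OB(OC1(C)C)B1OC(C)(C)C(C)(C)O1 (boron, kept only in 10); sodium perborate [Na+].[Na+].O[B-]1(O)OO[B-](O)(O)OO1 (oxygen at C6)
Why: Copper-catalysed conjugate borylation of the enone followed by stereoretentive C–B oxidation: the boryl-copper species should attack C6 on the cage face next to the flat C11 carbonyl because the endo acetate covers the other face, and C5 (alpha to the acetyl group) should settle in the mildly basic perborate medium with the acetyl group trans to the new hydroxyl and away from the ketal methoxy group.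

Step 6
Reactants: 11 cage beta-hydroxy ketone
Product: 13 cage alpha-ketol (C1 ketone; C11 carbinol bearing CH3; C6 OH; C5 2-hydroxypropan-2-yl; C8 OAc), via ketal triol 12 (not isolated)
Conditions: MeLi/CeCl3 (5 equiv each, premixed), THF, −78 °C; then 1 M HCl, THF, rt
Reagents that add atoms: methyllithium [Li]C; water O
Why: Organocerium 1,2-addition, non-basic and much faster with ketones than with the acetate, methylates both the C11 and the C4 carbonyl group, and the ketal, no longer deactivated by a neighbouring carbonyl group, is then hydrolysed by dilute acid; the new C11 centre (methyl expected anti to the C6 alkoxide) is cleared again in step 8.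

Step 7
Reactants: 13 cage alpha-ketol
Product: 14 cage 1,11-diol (C1 secondary carbinol; C11 tertiary carbinol; other groups as in 13)
Conditions: NaBH4, MeOH, 0 °C to rt
Reagents that add atoms: none
Why: Borohydride reduction of the only ketone left, chemoselective over the acetate; hydride should enter anti to the C11 methyl group, and the C1 carbinol centre is cleared in step 8.

Step 8
Reactants: 14 cage 1,11-diol
Product: 15 ring A keto aldehyde (C10 CH3 and CHO; C5 2-hydroxypropan-2-yl; C6 OH; C7 acetyl; C8 OAc; in equilibrium with the C1/O6 lactol)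
Conditions: Pb(OAc)4 (1.2 equiv), CH2Cl2, 0 °C to rt
Reagents that add atoms: none
Why: Criegee glycol cleavage of the C1–C11 bond removes the temporary ring and frees the C10 aldehyde and the C7 acetyl group without touching C5, C6, C7, C8 or C10; Pb(OAc)4 is preferred to NaIO4 because it also cleaves a rigid trans-diol.

Step 9
Reactants: 15 ring A keto aldehyde
Product: 17 ring A diene diol (C10 CH3 and vinyl; C7 isopropenyl; C6 OH; C5 2-hydroxypropan-2-yl; C8 OAc), via bis-hydroxysilane 16 (not isolated)
Conditions: Me3SiCH2Li/CeCl3 (6 equiv each, premixed), THF, −78 to 0 °C; cold 1 M HCl quench; crude 16: aq. HF, MeCN, rt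
Reagents that add atoms: (trimethylsilyl)methyllithium [Li]C[Si](C)(C)C
Why: Peterson olefination in its organocerium variant, whose low basicity spares the beta-acetoxy/beta-hydroxy ketone from E1cB loss, retro-aldol cleavage and epimerisation at C7, followed by acid-induced elimination of both beta-hydroxysilanes to the two terminal alkenes.

Step 10
Reactants: 17 ring A diene diol
Product: 18 allylic alcohol (C7 3-hydroxyprop-1-en-2-yl; other groups as in 17)
Conditions: SeO2 (0.3 equiv), t-BuOOH (2 equiv), CH2Cl2, 0 °C to rt
Reagents that add atoms: tert-butyl hydroperoxide CC(C)(C)OO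
Why: Riley-type allylic oxidation (ene reaction, then [2,3]-sigmatropic shift) of the isopropenyl methyl group, the only allylic CH3 in the molecule, since the vinyl group on quaternary C10 has no allylic C–H at all.

Step 11
Reactants: 18 allylic alcohol
Product: 20 alpha-methylene-gamma-lactone (cis-fused 6,12-olide; C5 2-hydroxypropan-2-yl; C8 OAc; C10 CH3 and vinyl), via hydroxy enal 19 (not isolated)
Conditions: activated MnO2 (excess), CH2Cl2, rt
Reagents that add atoms: none
Why: MnO2 oxidises the allylic alcohol to the enal, whose lactol with the cis C6 hydroxyl is oxidised further to the alpha-methylene lactone (a standard sesquiterpene-lactone endgame); the C8 oxygen is blocked as its acetate, so only the cis-fused ring B can form.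

Step 12
Reactants: 20 alpha-methylene-gamma-lactone
Product: 21 8-acetoxyelema-1,3,11(13)-trien-6,12-olide (C5 isopropenyl)
Conditions: Burgess reagent (MeO2CN−SO2N+Et3, 2 equiv), toluene, 60 °C
Reagents that add atoms: none
Why: Burgess dehydration (syn elimination through the sulfamate ester) of the only free, tertiary alcohol, which should take one of the six accessible methyl hydrogens rather than the hindered C5–H and so give the isopropenyl group.

Step 13
Reactants: 21 8-acetoxyelema-1,3,11(13)-trien-6,12-olide
Product: 23 8-acetoxy-11-hydroxyelema-1,3-dien-6,12-olide (11-OH syn to H6 and H7), via lithium enolate 22 (not isolated)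
Conditions: LiBH(s-Bu)3 (1.05 equiv), THF, −78 °C; then 2-(phenylsulfonyl)-3-phenyloxaziridine (1.5 equiv), −78 °C; AcOH quench
Reagents that add atoms: 2-(phenylsulfonyl)-3-phenyloxaziridine O=S(=O)(N1OC1c1ccccc1)c1ccccc1
Why: Conjugate hydride addition to the alpha-methylene lactone gives the lactone enolate regiospecifically and without external base (acetate and isolated alkenes untouched), and the Davis oxidation should occur on the convex face of the cis-fused bicycle, syn to H6 and H7, which sets C11 with oxygen exo and methyl endo.

Step 14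
Reactants: 23 8-acetoxy-11-hydroxyelema-1,3-dien-6,12-olide; 24 angelic acid
Product: 25 target CNP0140071.1
Conditions: 24, 2,4,6-trichlorobenzoyl chloride, Et3N, THF, rt (mixed anhydride, filtered); 23, LiN(SiMe3)2 (1.0 equiv), THF, −78 °C, then the anhydride, −78 to 0 °C; dilute HCl work-up
Reagents that add atoms: angelic acid C/C=C(/C)C(=O)O
Why: Acylation of the lithium alkoxide with the Yamaguchi mixed anhydride of angelic acid at low temperature and without nucleophilic catalyst, conditions under which the Z double bond should not isomerise; no stereocentre is touched.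

Compound list
1 | 2,3-dimethoxytoluene | COc1cccc(C)c1OC | starting material
2 | acetyl chloride | CC(=O)Cl | starting material
3 | 1-(3,4-dimethoxy-2-methylphenyl)ethanone | CC(=O)c1ccc(OC)c(OC)c1C | intermediate
4 | 1-(4-hydroxy-3-methoxy-2-methylphenyl)ethanone | CC(=O)c1ccc(O)c(OC)c1C | intermediate
5 | methanol | CO | starting material
6 | vinyl acetate | C=COC(C)=O | starting material
7 | 4-acetyl-6,6-dimethoxy-5-methylcyclohexa-2,4-dien-1-one (masked o-benzoquinone) | COC1(OC)C(=O)C=CC(C(C)=O)=C1C | intermediate
8 | rac-7-endo-acetoxy-5-acetyl-3,3-dimethoxy-4-methylbicyclo[2.2.2]oct-5-en-2-one (acetoxy syn to the enone bridge; both enantiomers) | O=C2C(OC)(OC)[C@@]1(C)C[C@H](OC(C)=O)[C@@H]2C=C1C(C)=O.O=C2C(OC)(OC)[C@]1(C)C[C@@H](OC(C)=O)[C@H]2C=C1C(C)=O | intermediate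
9 | (8S) enantiomer of 8, C7, C8 and C10 as in the target | O=C2C(OC)(OC)[C@@]1(C)C[C@H](OC(C)=O)[C@@H]2C=C1C(C)=O | intermediate
10 | cage beta-boryl ketone (C6 Bpin syn to the C1–C11 bridge) | O=C2C(OC)(OC)[C@@]1(C)C[C@H](OC(C)=O)[C@@H]2[C@@H](B3OC(C)(C)C(C)(C)O3)[C@@H]1C(C)=O | intermediate
11 | cage beta-hydroxy ketone (C6 OH syn to the C1–C11 bridge, C5 acetyl syn to the C8–C9 bridge) | O=C2C(OC)(OC)[C@@]1(C)C[C@H](OC(C)=O)[C@@H]2[C@@H](O)[C@@H]1C(C)=O | intermediate
12 | cage ketal triol (C11 OH expected syn to the C5–C6 bridge) | C[C@@]2(O)C(OC)(OC)[C@@]1(C)C[C@H](OC(C)=O)[C@@H]2[C@@H](O)[C@@H]1C(C)(C)O | intermediate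
13 | cage alpha-ketol (C1 ketone, C11 tertiary carbinol) | C[C@@]2(O)C(=O)[C@@]1(C)C[C@H](OC(C)=O)[C@@H]2[C@@H](O)[C@@H]1C(C)(C)O | intermediate
14 | cage 1,11-diol (trans-diol expected) | C[C@@]2(O)[C@@H](O)[C@@]1(C)C[C@H](OC(C)=O)[C@@H]2[C@@H](O)[C@@H]1C(C)(C)O | intermediate
15 | ring A keto aldehyde (open form of the C1/O6 lactol) | O=C[C@@]1(C)C[C@H](OC(C)=O)[C@@H](C(C)=O)[C@@H](O)[C@@H]1C(C)(C)O | intermediate
16 | bis(beta-hydroxysilane), epimers at the two new carbinol carbons | C[Si](C)(C)CC(O)[C@@]1(C)C[C@H](OC(C)=O)[C@@H](C(C)(O)C[Si](C)(C)C)[C@@H](O)[C@@H]1C(C)(C)O | intermediate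
17 | ring A diene diol | C=C[C@@]1(C)C[C@H](OC(C)=O)[C@@H](C(C)=C)[C@@H](O)[C@@H]1C(C)(C)O | intermediate
18 | allylic alcohol | C=C[C@@]1(C)C[C@H](OC(C)=O)[C@@H](C(=C)CO)[C@@H](O)[C@@H]1C(C)(C)O | intermediate
19 | hydroxy enal (closes to the lactol) | C=C[C@@]1(C)C[C@H](OC(C)=O)[C@@H](C(=C)C=O)[C@@H](O)[C@@H]1C(C)(C)O | intermediate
20 | alpha-methylene-gamma-lactone with C5 2-hydroxypropan-2-yl | C=C[C@@]1(C)C[C@H](OC(C)=O)[C@@H]2[C@@H](OC(=O)C2=C)[C@@H]1C(C)(C)O | intermediate
21 | 8-acetoxyelema-1,3,11(13)-trien-6,12-olide | C=C[C@@]1(C)C[C@H](OC(C)=O)[C@@H]2[C@@H](OC(=O)C2=C)[C@@H]1C(=C)C | intermediate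
22 | lithium enolate of the 11-methyl lactone | [Li+].C=C[C@@]1(C)C[C@H](OC(C)=O)[C@@H]2[C@@H](OC([O-])=C2C)[C@@H]1C(=C)C | intermediate
23 | 8-acetoxy-11-hydroxyelema-1,3-dien-6,12-olide | C=C[C@@]1(C)C[C@H](OC(C)=O)[C@@H]2[C@@H](OC(=O)[C@@]2(C)O)[C@@H]1C(=C)C | intermediate
24 | angelic acid, (Z)-2-methylbut-2-enoic acid | C/C=C(/C)C(=O)O | starting material
25 | CNP0140071.1 | C=C[C@@]1(C)C[C@H](OC(C)=O)[C@@H]2[C@@H](OC(=O)[C@@]2(C)OC(=O)/C(C)=C\C)[C@@H]1C(=C)C | target

Total step count: 14. Longest linear sequence: 14 steps (from 1).

Steps most likely to fail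

Step 3. The cycloaddition may be too slow at the methyl-bearing diene terminus beside the ketal, so the dienone could be lost by thermal decay while vinyl acetate oligomerises. The fallback sets out from 4. The dienone 7 is made in the same way but is intercepted with tert-butyl vinyl ether, a much stronger donor of the class for which this cycloaddition is best documented. This gives rac-7-endo-tert-butoxy-5-acetyl-3,3-dimethoxy-4-methylbicyclo[2.2.2]oct-5-en-2-one F1. The tert-butyl ether is then exchanged for the acetate with Ac2O and catalytic FeCl3 in Et2O, which comes back to the route at 8.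

Step 5. The boryl-copper addition may show poor facial selectivity, C5 may equilibrate incompletely, or water may be lost again from the beta-hydroxy ketone by a retro-oxa-Michael process.

Step 14. Acylation of the hindered tertiary alkoxide may be sluggish. That would leave time for Z-to-E isomerisation of the acyl donor and for 1,3-migration of the C8 acetyl group to the C11 alkoxide. The fallback sets out from 23. Acylation with 2-[bis(2,2,2-trifluoroethoxy)phosphoryl]propanoyl chloride (pyridine, DMAP, heating tolerated because nothing can isomerise) gives the 11-O-phosphonopropanoyl ester F2. A Still–Gennari olefination (KN(SiMe3)2, 18-crown-6, acetaldehyde, THF, −78 °C) then builds the Z-trisubstituted double bond on the ester already in place and comes back to the route at 25.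

Further compounds
F1 | step 3 | rac-7-endo-tert-butoxy-5-acetyl-3,3-dimethoxy-4-methylbicyclo[2.2.2]oct-5-en-2-one | O=C2C(OC)(OC)[C@@]1(C)C[C@H](OC(C)(C)C)[C@@H]2C=C1C(C)=O.O=C2C(OC)(OC)[C@]1(C)C[C@@H](OC(C)(C)C)[C@H]2C=C1C(C)=O
F2 | step 14 | 11-O-{2-[bis(2,2,2-trifluoroethoxy)phosphoryl]propanoyl} ester of 23 | C=C[C@@]1(C)C[C@H](OC(C)=O)[C@@H]2[C@@H](OC(=O)[C@@]2(C)OC(=O)C(C)P(=O)(OCC(F)(F)F)OCC(F)(F)F)[C@@H]1C(=C)C
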